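Ring A is made last, not carried through. Its ether-bearing carbon and methoxy-bearing carbon are C3 and C4 of a 3-aryloxy-4-methoxy-2-pyrone, its two neighbouring CH carbons are pyrone C5 and C6, and the carbon bearing chain carbon C7 plus the CH between it and the ether carbon come from a terminal alkyne. One thermal intramolecular [4+2] cycloaddition with loss of CO2 therefore forms ring A and closes the 15-membered macrocycle at once, so the diaryl ether oxygen is already in place on ring B and no aryl C–O coupling is needed. The precursor is the ring B pyrone ether whose C1–C7 chain (C5 as dioxolane, phenol as benzyl ether) ends in the alkyne.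

Key step: step 13

Remark: chain carbons are numbered C1 (on ring B) to C7 (on ring A) with the ketone at C5; the target has no stereocentre, so racemic intermediates are written without stereodescriptors.

Step 1
Reactants: 1 2-methoxyresorcinol; 2 methyl bromoacetate
Product: 3 methyl 2-(3-hydroxy-2-methoxyphenoxy)acetate
Conditions: 1 (2 equiv), K2CO3 (1.1 equiv), acetone, reflux; 2 (1 equiv) added slowly
Reagents that add atoms: none
Why: Williamson ether synthesis on a symmetrical diphenol, in which the excess of 1 and slow addition of 2 should hold the alkylation at the mono-ether stage while unchanged 1 is recovered.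

Step 2
Reactants: 3 methyl 2-(3-hydroxy-2-methoxyphenoxy)acetate; 4 allyl bromide
Product: 5 methyl 2-[2-methoxy-3-(prop-2-en-1-yloxy)phenoxy]acetate
Conditions: K2CO3, acetone, reflux
Reagents that add atoms: none
Why: Williamson ether synthesis of the remaining phenol with a reactive allylic bromide under carbonate conditions that leave the methyl ester intact.

Step 3
Reactants: 5 methyl 2-[2-methoxy-3-(prop-2-en-1-yloxy)phenoxy]acetate
Product: 7 methyl 2-[3-hydroxy-2-methoxy-4-(prop-2-en-1-yl)phenoxy]acetate, via ortho-dienone 6 (not isolated)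
Conditions: 1,2-dichlorobenzene, 185 °C
Reagents that add atoms: none
Why: Aromatic Claisen rearrangement, a [3,3]-sigmatropic shift that can deliver the allyl group productively only to the free ortho carbon of ring B (the other ortho carbon carries the methoxy group), followed by tautomerisation of dienone 6 to the phenol.

Step 4
Reactants: 7 methyl 2-[3-hydroxy-2-methoxy-4-(prop-2-en-1-yl)phenoxy]acetate
Product: 8 methyl 2-[3-(benzyloxy)-2-methoxy-4-(prop-2-en-1-yl)phenoxy]acetate
Conditions: BnBr, K2CO3, DMF, 60 °C
Reagents that add atoms: benzyl bromide, BrCc1ccccc1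
Why: Williamson benzylation of the hindered but acidic phenol, which masks it for the enolate chemistry ahead as an ether that withstands base, mild acid and heat.

Step 5
Reactants: 8 methyl 2-[3-(benzyloxy)-2-methoxy-4-(prop-2-en-1-yl)phenoxy]acetate
Product: 10 methyl 2-[3-(benzyloxy)-4-(3-hydroxypropyl)-2-methoxyphenoxy]acetate, via B-alkyl-9-BBN adduct 9 (not isolated)
Conditions: 9-BBN, THF, 0 °C → rt; then NaBO3·4H2O, H2O, rt
Reagents that add atoms: sodium perborate, [Na+].[O-]OB=O
Why: Anti-Markovnikov hydroboration of the terminal alkene with bulky 9-BBN and oxidation of the C–B bond with mild perborate, which spares the methyl ester that alkaline hydrogen peroxide could saponify.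

Step 6
Reactants: 10 methyl 2-[3-(benzyloxy)-4-(3-hydroxypropyl)-2-methoxyphenoxy]acetate
Product: 11 methyl 2-[3-(benzyloxy)-4-(3-chloropropyl)-2-methoxyphenoxy]acetate
Conditions: PPh3, CCl4, CH2Cl2, rt
Reagents that add atoms: carbon tetrachloride, ClC(Cl)(Cl)Cl
Why: Appel reaction, an SN2 displacement of an oxyphosphonium leaving group by chloride, chosen because a primary chloride is inert to the ester enolate and the carbonate base of the next two steps and is activated later by iodide.

Step 7
Reactants: 11 methyl 2-[3-(benzyloxy)-4-(3-chloropropyl)-2-methoxyphenoxy]acetate; 12 (E)-3-ethoxyacryloyl chloride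
Product: 15 3-[3-(benzyloxy)-4-(3-chloropropyl)-2-methoxyphenoxy]-4-hydroxy-2H-pyran-2-one, via enol ether keto ester 13 (not isolated), via formyl keto ester 14 (not isolated)
Conditions: LiN(SiMe3)2 (2.2 equiv), THF, −78 °C; 12 (1.1 equiv), −78 → 0 °C; then 2 M HCl, 50 °C
Reagents that add atoms: water, O
Why: Crossed Claisen condensation of the lithium ester enolate with the acid chloride (the second equivalent of base absorbs the acidic product), then acid hydrolysis of the vinylogous ester to a formyl ketone whose enol oxygen lactonises onto the methyl ester, the known ring closure of 3,5-dioxo esters to 4-hydroxy-2-pyrones, under acid too mild to cyclodehydrate the aryloxy ketone onto ring B.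

Step 8
Reactants: 15 3-[3-(benzyloxy)-4-(3-chloropropyl)-2-methoxyphenoxy]-4-hydroxy-2H-pyran-2-one
Product: 16 3-[3-(benzyloxy)-4-(3-chloropropyl)-2-methoxyphenoxy]-4-methoxy-2H-pyran-2-one
Conditions: Me2SO4, K2CO3, acetone, reflux
Reagents that add atoms: dimethyl sulfate, COS(=O)(=O)OC
Why: O-Alkylation of the vinylogous acid with dimethyl sulfate and carbonate in acetone, conditions under which 4-hydroxy-2-pyrones are known to react mainly at the C4 oxygen to give 4-methoxy-2-pyrones.

Step 9
Reactants: 17 allyl acetoacetate; 18 propargyl bromide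
Product: 19 allyl 3-oxohept-6-ynoate
Conditions: LiN(i-Pr)2 (2.1 equiv), THF, 0 °C; 18, −78 → 0 °C; 1 M HCl
Reagents that add atoms: none
Why: γ-Alkylation of the acetoacetate dianion, whose more basic terminal carbanion reacts selectively with the propargylic bromide, with the allyl ester chosen so that it can be removed later under neutral conditions.

Step 10
Reactants: 16 3-[3-(benzyloxy)-4-(3-chloropropyl)-2-methoxyphenoxy]-4-methoxy-2H-pyran-2-one; 19 allyl 3-oxohept-6-ynoate
Product: 21 allyl 2-{3-[2-(benzyloxy)-3-methoxy-4-(4-methoxy-2-oxo-2H-pyran-3-yloxy)phenyl]propyl}-3-oxohept-6-ynoate (racemic), via iodide 20 (not isolated)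
Conditions: 19 (1.5 equiv), K2CO3, NaI (cat.), DMF, 60 °C
Reagents that add atoms: none
Why: C-Alkylation of the β-keto ester potassium enolate by the primary halide, accelerated by Finkelstein exchange to iodide 20, under carbonate conditions mild enough for the methoxypyrone, the new stereocentre being formed as a racemate and removed in the next step.

Step 11
Reactants: 21 allyl 2-{3-[2-(benzyloxy)-3-methoxy-4-(4-methoxy-2-oxo-2H-pyran-3-yloxy)phenyl]propyl}-3-oxohept-6-ynoate
Product: 23 3-[3-(benzyloxy)-2-methoxy-4-(5-oxonon-8-yn-1-yl)phenoxy]-4-methoxy-2H-pyran-2-one, via keto acid 22 (not isolated)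
Conditions: Pd(PPh3)4 (cat.), morpholine (3 equiv), THF, rt → 45 °C
Reagents that add atoms: none
Why: Tsuji–Trost deallylation, in which zerovalent palladium ionises the allyl ester and morpholine traps the allyl fragment, followed by spontaneous decarboxylation of β-keto acid 22, which avoids the hydroxide or hot halide conditions that would attack the pyrone.

Step 12
Reactants: 23 3-[3-(benzyloxy)-2-methoxy-4-(5-oxonon-8-yn-1-yl)phenoxy]-4-methoxy-2H-pyran-2-one
Product: 24 3-[3-(benzyloxy)-4-{4-[2-(but-3-yn-1-yl)-1,3-dioxolan-2-yl]butyl}-2-methoxyphenoxy]-4-methoxy-2H-pyran-2-one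
Conditions: (Me3SiOCH2)2, Me3SiOTf (cat.), CH2Cl2, −78 → −20 °C; pyridine quench
Reagents that add atoms: 1,2-bis(trimethylsilyloxy)ethane, C[Si](C)(C)OCCO[Si](C)(C)C
Why: Ketalisation by silyl transfer catalysed by Me3SiOTf at low temperature, a non-aqueous method driven by formation of hexamethyldisiloxane, which should leave the acid-sensitive methoxypyrone, the benzyl ether and the alkyne untouched.

Step 13
Reactants: 24 3-[3-(benzyloxy)-4-{4-[2-(but-3-yn-1-yl)-1,3-dioxolan-2-yl]butyl}-2-methoxyphenoxy]-4-methoxy-2H-pyran-2-one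
Product: 26 O-benzyl juglanin A ethylene ketal, via bridged lactone 25 (not isolated)
Conditions: 1,2-dichlorobenzene (0.002 M), BHT (cat.), 230 °C, sealed tube
Reagents that add atoms: none
Why: The pyrone diene (C3=C4–C5=C6) and the tethered alkyne combine in a thermal [4+2] cycloaddition to bridged lactone 25, which expels CO2 by cycloreversion, so the sequence is irreversible and ends in the benzene ring A. The closest known reaction type is the intramolecular 2-pyrone–alkyne Diels–Alder reaction with CO2 loss that has been used to build the arene of strained cyclophanes. Ring A closes by cycloaddition–cycloreversion from the four pyrone carbons and the two alkyne carbons, and the 15-membered ring closes in the same event in the bridging mode, because the 12-atom tether (ether oxygen, the para axis of ring B, C1–C7) joins pyrone C3 to the alkyne carbon that bonds to C6, which leaves ring A meta-bridged. No stereocentre remains, since the two bridgeheads of 25 become aromatic carbons. The step needs the orientation in which the alkyne CH bonds to the fully substituted C3 and the chain-bearing alkyne carbon to the unsubstituted C6; this is expected on steric grounds, because the reverse orientation would join two fully substituted carbons beside the aryloxy group. High dilution should suppress intermolecular cycloaddition, the dioxolane prevents thermal Conia-ene cyclisation of a free C5 ketone onto the alkyne, and the benzyl ether is inert to heat.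

Step 14
Reactants: 26 O-benzyl juglanin A ethylene ketal
Product: 28 juglanin A, via juglanin A ethylene ketal 27 (not isolated)
Conditions: H2 (1 atm), 10% Pd/C, THF–MeOH, rt; then 2 M HCl, rt
Reagents that add atoms: water, O
Why: Hydrogenolysis of the benzyl aryl ether over Pd/C followed in the same flask by acid-catalysed hydrolysis of the dioxolane, two standard deprotections that the diaryl ether, the aryl methyl ethers and the dialkyl ketone should survive.

Compound list
1 | 2-methoxyresorcinol (2-methoxybenzene-1,3-diol) | COc1c(O)cccc1O | starting material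
2 | methyl bromoacetate | COC(=O)CBr | starting material
3 | methyl 2-(3-hydroxy-2-methoxyphenoxy)acetate | COC(=O)COc1cccc(O)c1OC | intermediate
4 | allyl bromide (3-bromoprop-1-ene) | C=CCBr | starting material
5 | methyl 2-[2-methoxy-3-(prop-2-en-1-yloxy)phenoxy]acetate | COC(=O)COc1cccc(OCC=C)c1OC | intermediate
6 | methyl 2-{[2-methoxy-3-oxo-4-(prop-2-en-1-yl)cyclohexa-1,5-dien-1-yl]oxy}acetate (ortho-dienone, racemic) | COC(=O)COC1=C(OC)C(=O)C(CC=C)C=C1 | intermediate
7 | methyl 2-[3-hydroxy-2-methoxy-4-(prop-2-en-1-yl)phenoxy]acetate | COC(=O)COc1ccc(CC=C)c(O)c1OC | intermediate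
8 | methyl 2-[3-(benzyloxy)-2-methoxy-4-(prop-2-en-1-yl)phenoxy]acetate | COC(=O)COc1ccc(CC=C)c(OCc2ccccc2)c1OC | intermediate
9 | methyl 2-{3-(benzyloxy)-4-[3-(9-borabicyclo[3.3.1]nonan-9-yl)propyl]-2-methoxyphenoxy}acetate | COC(=O)COc1ccc(CCCB2C3CCCC2CCC3)c(OCc2ccccc2)c1OC | intermediate
10 | methyl 2-[3-(benzyloxy)-4-(3-hydroxypropyl)-2-methoxyphenoxy]acetate | COC(=O)COc1ccc(CCCO)c(OCc2ccccc2)c1OC | intermediate
11 | methyl 2-[3-(benzyloxy)-4-(3-chloropropyl)-2-methoxyphenoxy]acetate | COC(=O)COc1ccc(CCCCl)c(OCc2ccccc2)c1OC | intermediate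
12 | (E)-3-ethoxyacryloyl chloride | CCO/C=C/C(=O)Cl | starting material
13 | methyl (4E)-2-[3-(benzyloxy)-4-(3-chloropropyl)-2-methoxyphenoxy]-5-ethoxy-3-oxopent-4-enoate (racemic, readily enolised) | CCO/C=C/C(=O)C(Oc1ccc(CCCCl)c(OCc2ccccc2)c1OC)C(=O)OC | intermediate
14 | methyl (4Z)-2-[3-(benzyloxy)-4-(3-chloropropyl)-2-methoxyphenoxy]-5-hydroxy-3-oxopent-4-enoate (enol form of the 5-oxo compound, racemic) | O/C=C\C(=O)C(Oc1ccc(CCCCl)c(OCc2ccccc2)c1OC)C(=O)OC | intermediate
15 | 3-[3-(benzyloxy)-4-(3-chloropropyl)-2-methoxyphenoxy]-4-hydroxy-2H-pyran-2-one | OC1=C(Oc2ccc(CCCCl)c(OCc3ccccc3)c2OC)C(=O)OC=C1 | intermediate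
16 | 3-[3-(benzyloxy)-4-(3-chloropropyl)-2-methoxyphenoxy]-4-methoxy-2H-pyran-2-one | COC1=C(Oc2ccc(CCCCl)c(OCc3ccccc3)c2OC)C(=O)OC=C1 | intermediate
17 | allyl acetoacetate (prop-2-en-1-yl 3-oxobutanoate) | CC(=O)CC(=O)OCC=C | starting material
18 | propargyl bromide (3-bromoprop-1-yne) | C#CCBr | starting material
19 | allyl 3-oxohept-6-ynoate | C#CCCC(=O)CC(=O)OCC=C | intermediate
20 | 3-[3-(benzyloxy)-4-(3-iodopropyl)-2-methoxyphenoxy]-4-methoxy-2H-pyran-2-one | COC1=C(Oc2ccc(CCCI)c(OCc3ccccc3)c2OC)C(=O)OC=C1 | intermediate
21 | allyl 2-{3-[2-(benzyloxy)-3-methoxy-4-(4-methoxy-2-oxo-2H-pyran-3-yloxy)phenyl]propyl}-3-oxohept-6-ynoate (racemic) | COC1=C(Oc2ccc(CCCC(C(=O)OCC=C)C(=O)CCC#C)c(OCc3ccccc3)c2OC)C(=O)OC=C1 | intermediate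
22 | 2-{3-[2-(benzyloxy)-3-methoxy-4-(4-methoxy-2-oxo-2H-pyran-3-yloxy)phenyl]propyl}-3-oxohept-6-ynoic acid (racemic) | COC1=C(Oc2ccc(CCCC(C(=O)O)C(=O)CCC#C)c(OCc3ccccc3)c2OC)C(=O)OC=C1 | intermediate
23 | 3-[3-(benzyloxy)-2-methoxy-4-(5-oxonon-8-yn-1-yl)phenoxy]-4-methoxy-2H-pyran-2-one | COC1=C(Oc2ccc(CCCCC(=O)CCC#C)c(OCc3ccccc3)c2OC)C(=O)OC=C1 | intermediate
24 | 3-[3-(benzyloxy)-4-{4-[2-(but-3-yn-1-yl)-1,3-dioxolan-2-yl]butyl}-2-methoxyphenoxy]-4-methoxy-2H-pyran-2-one | COC1=C(Oc2ccc(CCCCC3(CCC#C)OCCO3)c(OCc3ccccc3)c2OC)C(=O)OC=C1 | intermediate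
25 | bridged lactone (2-oxabicyclo[2.2.2]octa-5,7-dien-3-one) formed by bonding pyrone C3 to the alkyne CH and pyrone C6 to the chain-bearing alkyne carbon, macrocycle closed (racemic) | COC1=CC2OC(=O)C1(C=C2CCC3(OCCO3)CCCCc4ccc5c(OC)c4OCc6ccccc6)O5 | intermediate
26 | O-benzyl juglanin A ethylene ketal (ring B phenol as benzyl ether, C5 ketone as 1,3-dioxolane) | COc1ccc2cc1Oc1ccc(c(OCc3ccccc3)c1OC)CCCCC1(OCCO1)CC2 | intermediate
27 | juglanin A ethylene ketal (free ring B phenol, C5 ketone as 1,3-dioxolane) | COc1ccc2cc1Oc1ccc(c(O)c1OC)CCCCC1(OCCO1)CC2 | intermediate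
28 | juglanin A | COc1ccc2cc1Oc1ccc(c(O)c1OC)CCCCC(=O)CC2 | target

Total step count: 14 (13 in the main line, one for fragment 19).
Longest linear sequence: 13 steps (steps 1–8 and 10–14).

Steps most likely to fail

Step 13. The unactivated alkyne may cycloadd too slowly to compete with thermal decomposition or intermolecular reaction, or it may add in the reverse orientation (chain-bearing carbon to pyrone C3), which would give the ortho-fused 14-membered isomer. The fallback sets out from 24 and replaces the alkyne by an activated, polarised alkyne equivalent. Markovnikov hydrothiolation (PhSH, Pd(OAc)2 cat., THF, 40 °C) should give the 2-(phenylsulfanyl)alkene F1, and oxidation (mCPBA, NaHCO3, CH2Cl2, 0 °C) the 2-(phenylsulfonyl)alkene F2. Its unsubstituted CH2 terminus is the electrophilic one and therefore pairs with the nucleophilic pyrone C3, which fixes the required orientation. Heating F2 at high dilution (toluene, 110–140 °C) should give the sulfonyl bridged lactone F3, which loses CO2 to the sulfonylcyclohexadiene F4. Elimination of benzenesulfinic acid (DBU) then aromatises ring A and returns the route to 26. Pyrone Diels–Alder reactions of vinyl sulfones as alkyne surrogates are known chemistry.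

Step 7. The enolate may be acylated on oxygen or twice, and the ring closure may stall at the open-chain stage or be diverted by acid-induced cyclodehydration onto ring B. The fallback sets out from 11 and builds the same carbon chain by two separate C–C bond formations. C-Acetylation (LiN(SiMe3)2, THF, −78 °C; N-acetylimidazole) should give the 2-aryloxyacetoacetate F5. Its dianion (LiN(i-Pr)2, 2.2 equiv, THF, −78 → 0 °C) is formylated at the terminal methyl carbon with ethyl formate, the known acylation of β-keto ester dianions. Acidification gives 14, from which the route continues to 15 as before.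

Step 8. The ambident pyronolate may be methylated at the lactone carbonyl oxygen, which would give the isomeric 2-methoxy-4-pyranone. The fallback sets out from 15 and replaces the kinetic alkylation by acid-catalysed vinylogous Fischer etherification under equilibrating conditions (MeOH, HC(OMe)3, cat. H2SO4, 60 °C). This is the way vinylogous carboxylic acids are converted to their methyl vinylogous esters under thermodynamic control, and it leads directly to 16. No new compound arises (F0).

Further compounds
F1 | step 13 | 3-[3-(benzyloxy)-2-methoxy-4-(4-{2-[3-(phenylsulfanyl)but-3-en-1-yl]-1,3-dioxolan-2-yl}butyl)phenoxy]-4-methoxy-2H-pyran-2-one | COC1=C(Oc2ccc(CCCCC3(CCC(=C)Sc4ccccc4)OCCO3)c(OCc3ccccc3)c2OC)C(=O)OC=C1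
F2 | step 13 | 3-[3-(benzyloxy)-2-methoxy-4-(4-{2-[3-(phenylsulfonyl)but-3-en-1-yl]-1,3-dioxolan-2-yl}butyl)phenoxy]-4-methoxy-2H-pyran-2-one | COC1=C(Oc2ccc(CCCCC3(CCC(=C)S(=O)(=O)c4ccccc4)OCCO3)c(OCc3ccccc3)c2OC)C(=O)OC=C1
F3 | step 13 | sulfonyl bridged lactone from F2 (CH2 bonded to former pyrone C3, sulfonyl-bearing carbon bonded to former pyrone C6; racemic diastereomers) | COC1=CC2OC(=O)C1(CC2(S(=O)(=O)c7ccccc7)CCC3(OCCO3)CCCCc4ccc5c(OC)c4OCc6ccccc6)O5
F4 | step 13 | sulfonylcyclohexadiene formed from F3 by loss of CO2 (macrocycle closed, racemic) | COC1=C2CC(S(=O)(=O)c3ccccc3)(C=C1)CCC1(OCCO1)CCCCc1ccc(O2)c(OC)c1OCc1ccccc1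
F5 | step 7 | methyl 2-[3-(benzyloxy)-4-(3-chloropropyl)-2-methoxyphenoxy]-3-oxobutanoate (racemic) | CC(=O)C(Oc1ccc(CCCCl)c(OCc2ccccc2)c1OC)C(=O)OC
F0 | step 8 | none | none
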